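**Plan**

- Retrosynthetic cuts (benzofuran numbering): first the C5–prenyl bond at the acyl-bearing quaternary carbon, then the enol-ether bond O1–C7a, then in one stroke the two ring C–C bonds C3a–C7a (the ring-fusion bond) and C4–C5. This leaves a γ-butyrolactone and a 3,3-disubstituted pyran-2,4-dione.
- Enabling feature: O1–C2–C3–C3a–C4(=O) is a latent γ-butyrolactone, because the furan oxygen and the C4 carbonyl carbon are 1,4-related. C7a–C7–C6–C5 plus the isobutyryl carbon is a latent pyran-2,4-dione, because the carbocycle is a 1,3,5-triketone.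
- Forward order: the pyrandione (steps 1–3) and the lactone (steps 4–7) are made separately. Their anionic union closes the six-membered carbocycle (step 8), acid then closes the dihydrofuran ring (step 9), and C5 is prenylated last (step 10).
- Stereochemistry: C7 comes from a palladium-catalysed asymmetric prenylation. The two carbinol centres come from Sharpless epoxidation of nerol, relayed through a Payne rearrangement (one inversion) and carried into the furan with retention. C5 comes from prenylation anti to the C7 prenyl group, reinforced by the ligand.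

Key step: step 8

Assumption: the absolute sense of induction of the DACH-phenyl Trost ligand with the two flat enolates of steps 3 and 10 cannot be assigned in advance; the (R,R)-ligand is written for step 3, and its antipode would be used if that step shows the opposite sense. In step 10 the ligand enantiomer is chosen to match the substrate.

**Route**

Step 1
Reactants: 1 ethyl 2-methyl-3-oxobutanoate (2.1 equiv); 2 methyl 2-methylpropanoate (1.0 equiv)
Product: 3 ethyl 2,6-dimethyl-3,5-dioxoheptanoate
Conditions: NaH, THF, 0 °C; n-BuLi, 0 °C; then 2, 0 → 23 °C; aq. HCl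
Reagents that add atoms: none
Why: Weiler dianion acylation (crossed Claisen condensation), in which the more basic terminal carbanion of the 1,3-dianion attacks the ester and the excess dianion absorbs the acidic proton of the new 1,3-diketone; the α-stereocenter is irrelevant because it is made quaternary in step 3.

Step 2
Reactants: 3 ethyl 2,6-dimethyl-3,5-dioxoheptanoate
Product: 4 4-hydroxy-3-methyl-6-(propan-2-yl)-2H-pyran-2-one
Conditions: DBU, PhMe, 110 °C; aq. HCl
Reagents that add atoms: none
Why: Base-mediated enol lactonization of a 3,5-dioxo ester (6-exo-trig attack of the C5 enolate oxygen on the ester) should give the aromatic 4-hydroxy-2-pyrone with loss of ethanol.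

Step 3
Reactants: 4 4-hydroxy-3-methyl-6-(propan-2-yl)-2H-pyran-2-one; 5 3-methylbut-2-en-1-yl acetate (prenyl acetate)
Product: 6 (3R)-3-methyl-3-(3-methylbut-2-en-1-yl)-6-(propan-2-yl)-2H-pyran-2,4(3H)-dione
Conditions: Pd2(dba)3·CHCl3 (2.5 mol%), (R,R)-DACH-phenyl Trost ligand (7.5 mol%), Et3N, CH2Cl2, 0 → 23 °C
Reagents that add atoms: none
Why: Tsuji–Trost asymmetric allylic alkylation, in which the acidic pyrone attacks the π-prenyl complex at its unsubstituted terminus from outside the metal, O-prenylation is reversible under zerovalent palladium so the C3-quaternary dione should accumulate, and the chiral pocket of the ligand differentiates the two faces of the planar pyronate to set the quaternary stereocenter.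

Step 4
Reactants: 7 nerol, (2Z)-3,7-dimethylocta-2,6-dien-1-ol
Product: 8 [(2R,3S)-3-methyl-3-(4-methylpent-3-en-1-yl)oxiran-2-yl]methanol
Conditions: Ti(OiPr)4 (5 mol%), D-(−)-diethyl tartrate (6 mol%), t-BuOOH, 4 Å MS, CH2Cl2, −20 °C
Reagents that add atoms: tert-butyl hydroperoxide, CC(C)(C)OO
Why: Sharpless asymmetric epoxidation touches only the allylic 2,3-alkene, and D-(−)-tartrate delivers oxygen to the face that gives the (2R,3S)-epoxide, which fixes the tertiary C–O stereocenter.

Step 5
Reactants: 8 [(2R,3S)-3-methyl-3-(4-methylpent-3-en-1-yl)oxiran-2-yl]methanol; 9 diethyl propanedioate (diethyl malonate)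
Product: 10 ethyl (5S)-5-[(2S)-2-hydroxy-6-methylhept-5-en-2-yl]-2-oxooxolane-3-carboxylate (both C3 epimers)
Conditions: NaOEt, EtOH, 78 °C; aq. HCl
Reagents that add atoms: none
Why: Payne rearrangement (3-exo-tet attack of the C1 alkoxide on C2 with inversion) exposes a terminal epoxide that the malonate anion opens at its CH2, and the resulting secondary alkoxide lactonizes (5-exo-trig); the tertiary C–O bond is never broken and the secondary carbinol is inverted once, which should give the (S,S) array.

Step 6
Reactants: 10 ethyl (5S)-5-[(2S)-2-hydroxy-6-methylhept-5-en-2-yl]-2-oxooxolane-3-carboxylate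
Product: 11 (5S)-5-[(2S)-2-hydroxy-6-methylhept-5-en-2-yl]oxolan-2-one
Conditions: LiCl, H2O, DMSO, 150 °C
Reagents that add atoms: none
Why: Krapcho dealkoxycarbonylation (chloride dealkylates the ester, the β-carbonyl carboxylate loses CO2) removes the activating ester without touching either carbinol centre.

Step 7
Reactants: 11 (5S)-5-[(2S)-2-hydroxy-6-methylhept-5-en-2-yl]oxolan-2-one
Product: 12 (5S)-5-[(2S)-6-methyl-2-(triethylsilyloxy)hept-5-en-2-yl]oxolan-2-one
Conditions: Et3SiOTf, 2,6-lutidine, CH2Cl2, −78 → 0 °C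
Reagents that add atoms: triethylsilyl trifluoromethanesulfonate, CC[Si](CC)(CC)OS(=O)(=O)C(F)(F)F
Why: Silyl triflate silylation of the hindered tertiary alcohol keeps this oxygen from acting as a nucleophile in step 8 and from closing a six-membered ether ring in step 9.

Step 8
Reactants: 12 (5S)-5-[(2S)-6-methyl-2-(triethylsilyloxy)hept-5-en-2-yl]oxolan-2-one; 6 (3R)-3-methyl-3-(3-methylbut-2-en-1-yl)-6-(propan-2-yl)-2H-pyran-2,4(3H)-dione
Product: 14 (6S)-3,5-dihydroxy-4-[(2S,3S)-2-hydroxy-3,7-dimethyl-3-(triethylsilyloxy)oct-6-en-1-yl]-6-methyl-6-(3-methylbut-2-en-1-yl)-2-(2-methylpropanoyl)cyclohexa-2,4-dien-1-one, via acyl lactone 13 (not isolated)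
Conditions: LiN(SiMe3)2 (2.1 equiv), THF, −78 °C; 6, −78 → 0 °C; AcOH (1.0 equiv), 23 → 50 °C; aq. HCl, 0 °C
Reagents that add atoms: none
Why: Proposed new method: the lithium enolate of 12 should attack the lactone carbonyl of 6, a vinylogous anhydride carbonyl and its most electrophilic site, and collapse of the adduct opens the pyran ring to give acyl lactone 13 with its 1,3-diketone unmasked as the enolate (first bond, lactone α-carbon to the former pyrandione C2); once the buffer returns one proton to the β-keto lactone, the central carbon of that diketonate attacks the γ-lactone carbonyl and expels the ring oxygen as the free secondary alcohol (second bond, lactone carbonyl carbon to the diketone carbon). The closest known reaction types are the crossed Claisen acylation of lactone enolates by active esters and the biomimetic Claisen cyclization of 3,5,7-triketo esters to acylphloroglucinols, run here as one anionic domino. The six-membered carbocycle closes in a 6-(enolexo)-exo-trig mode while the γ-lactone ring opens in the same event. No new stereocenter is created: the lactone α-carbon becomes sp2, the quaternary carbon from 6 cannot epimerize and the two carbinol centres are spectators. The step needs site selectivity in the first acylation (secured by the anhydride-like carbonyl and the absence of acidic protons in 6), C- over O-acylation in the ring closure (O-acylation only gives a reactive enol lactone that re-enters, whereas C-acylation ends in the much more stabilized 2-acyl-1,3-dione anion), and one proton equivalent to keep the lactone carbonyl electrophilic (the acetic acid buffer).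

Step 9
Reactants: 14 (6S)-3,5-dihydroxy-4-[(2S,3S)-2-hydroxy-3,7-dimethyl-3-(triethylsilyloxy)oct-6-en-1-yl]-6-methyl-6-(3-methylbut-2-en-1-yl)-2-(2-methylpropanoyl)cyclohexa-2,4-dien-1-one
Product: 16 (2S,7S)-4-hydroxy-2-[(2S)-2-hydroxy-6-methylhept-5-en-2-yl]-7-methyl-7-(3-methylbut-2-en-1-yl)-5-(2-methylpropanoyl)-2,3-dihydro-1-benzofuran-6(7H)-one, via silyl ether 15 (not isolated)
Conditions: CSA (10 mol%), 4 Å MS, CH2Cl2, 23 °C; then HF·pyridine, THF, 0 → 23 °C
Reagents that add atoms: none
Why: Acid-catalysed cyclodehydration (5-exo-trig hemiketalization of the secondary hydroxyl, then loss of water) should close the dihydrofuran onto the free enol carbon next to the methyl/prenyl carbon, because the other carbonyl is held in the hydrogen-bonded chelate with the acyl group; the C–O bond of the carbinol carbon is not broken (retention), and fluoride then removes the silyl group.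

Step 10
Reactants: 16 (2S,7S)-4-hydroxy-2-[(2S)-2-hydroxy-6-methylhept-5-en-2-yl]-7-methyl-7-(3-methylbut-2-en-1-yl)-5-(2-methylpropanoyl)-2,3-dihydro-1-benzofuran-6(7H)-one; 5 3-methylbut-2-en-1-yl acetate (prenyl acetate)
Product: 17 (2S,5R,7S)-2-[(2S)-2-hydroxy-6-methylhept-5-en-2-yl]-7-methyl-5,7-bis(3-methylbut-2-en-1-yl)-5-(2-methylpropanoyl)-2,3-dihydro-1-benzofuran-4,6(5H,7H)-dione
Conditions: Pd2(dba)3·CHCl3 (2.5 mol%), DACH-phenyl Trost ligand (7.5 mol%, matched enantiomer), Et3N, CH2Cl2, 0 °C
Reagents that add atoms: none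
Why: Tsuji–Trost allylic alkylation of the 2-acyl-1,3-dione enolate, in which outer-sphere C-attack at the CH2 terminus of the π-prenyl complex creates the last quaternary centre, the electrophile should enter anti to the larger prenyl group on the neighbouring quaternary carbon (cis to its methyl), a bias the ligand is chosen to reinforce, and O-prenyl by-products re-ionize under zerovalent palladium.

**Compound list**

1 | ethyl 2-methyl-3-oxobutanoate (racemic) | CCOC(=O)C(C)C(C)=O | starting material
2 | methyl 2-methylpropanoate (methyl isobutyrate) | COC(=O)C(C)C | starting material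
3 | ethyl 2,6-dimethyl-3,5-dioxoheptanoate (racemic, drawn as the triketo form) | CCOC(=O)C(C)C(=O)CC(=O)C(C)C | intermediate
4 | 4-hydroxy-3-methyl-6-(propan-2-yl)-2H-pyran-2-one | CC(C)C1=CC(O)=C(C)C(=O)O1 | intermediate
5 | 3-methylbut-2-en-1-yl acetate (prenyl acetate) | CC(C)=CCOC(C)=O | starting material
6 | (3R)-3-methyl-3-(3-methylbut-2-en-1-yl)-6-(propan-2-yl)-2H-pyran-2,4(3H)-dione | CC(C)C1=CC(=O)[C@@](C)(CC=C(C)C)C(=O)O1 | intermediate
7 | nerol, (2Z)-3,7-dimethylocta-2,6-dien-1-ol | CC(C)=CCC/C(C)=C\CO | starting material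
8 | [(2R,3S)-3-methyl-3-(4-methylpent-3-en-1-yl)oxiran-2-yl]methanol | CC(C)=CCC[C@]1(C)O[C@@H]1CO | intermediate
9 | diethyl propanedioate (diethyl malonate) | CCOC(=O)CC(=O)OCC | starting material
10 | ethyl (5S)-5-[(2S)-2-hydroxy-6-methylhept-5-en-2-yl]-2-oxooxolane-3-carboxylate (both C3 epimers) | CC(C)=CCC[C@](C)(O)[C@@H]1CC(C(=O)OCC)C(=O)O1 | intermediate
11 | (5S)-5-[(2S)-2-hydroxy-6-methylhept-5-en-2-yl]oxolan-2-one | CC(C)=CCC[C@](C)(O)[C@@H]1CCC(=O)O1 | intermediate
12 | (5S)-5-[(2S)-6-methyl-2-(triethylsilyloxy)hept-5-en-2-yl]oxolan-2-one | CC(C)=CCC[C@](C)(O[Si](CC)(CC)CC)[C@@H]1CCC(=O)O1 | intermediate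
13 | (5S)-3-[(2R)-2,6-dimethyl-2-(3-methylbut-2-en-1-yl)-3,5-dioxoheptanoyl]-5-[(2S)-6-methyl-2-(triethylsilyloxy)hept-5-en-2-yl]oxolan-2-one (C3 epimers, present as its enolate) | CC(C)=CCC[C@](C)(O[Si](CC)(CC)CC)[C@@H]1CC(C(=O)[C@](C)(CC=C(C)C)C(=O)CC(=O)C(C)C)C(=O)O1 | intermediate
14 | (6S)-3,5-dihydroxy-4-[(2S,3S)-2-hydroxy-3,7-dimethyl-3-(triethylsilyloxy)oct-6-en-1-yl]-6-methyl-6-(3-methylbut-2-en-1-yl)-2-(2-methylpropanoyl)cyclohexa-2,4-dien-1-one (one enol tautomer of the cyclohexane-1,3,5-trione) | CC(C)=CCC[C@](C)(O[Si](CC)(CC)CC)[C@@H](O)CC1=C(O)[C@](C)(CC=C(C)C)C(=O)C(C(=O)C(C)C)=C1O | intermediate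
15 | (2S,7S)-4-hydroxy-7-methyl-7-(3-methylbut-2-en-1-yl)-2-[(2S)-6-methyl-2-(triethylsilyloxy)hept-5-en-2-yl]-5-(2-methylpropanoyl)-2,3-dihydro-1-benzofuran-6(7H)-one (one enol tautomer) | CC(C)=CCC[C@](C)(O[Si](CC)(CC)CC)[C@@H]1CC2=C(O1)[C@](C)(CC=C(C)C)C(=O)C(C(=O)C(C)C)=C2O | intermediate
16 | (2S,7S)-4-hydroxy-2-[(2S)-2-hydroxy-6-methylhept-5-en-2-yl]-7-methyl-7-(3-methylbut-2-en-1-yl)-5-(2-methylpropanoyl)-2,3-dihydro-1-benzofuran-6(7H)-one (one enol tautomer) | CC(C)=CCC[C@](C)(O)[C@@H]1CC2=C(O1)[C@](C)(CC=C(C)C)C(=O)C(C(=O)C(C)C)=C2O | intermediate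
17 | (2S,5R,7S)-2-[(2S)-2-hydroxy-6-methylhept-5-en-2-yl]-7-methyl-5,7-bis(3-methylbut-2-en-1-yl)-5-(2-methylpropanoyl)-2,3-dihydro-1-benzofuran-4,6(5H,7H)-dione | CC(C)=CCC[C@](C)(O)[C@@H]1CC2=C(O1)[C@](C)(CC=C(C)C)C(=O)[C@](CC=C(C)C)(C(=O)C(C)C)C2=O | target

**Step count and risks**

Total steps: 10. Longest linear sequence: 7 steps (steps 4–10, from nerol).

Steps most likely to fail:

1. Step 8 (proposed new method). The acylation may stall through proton transfer from the first-formed β-keto lactone to unreacted enolate. The stabilized diketonate may also be too sluggish to C-acylate the lactone, or the silyl group may migrate to the liberated alkoxide. Fallback, setting out from 12 and 6 and rejoining at 16, by known reactions run stepwise: Claisen acylation at −78 °C with an acidic quench isolates acyl lactone 13. Korte acyl-lactone rearrangement of 13 (HCl, MeOH) would give methyl (5S)-5-[(2S)-2-hydroxy-6-methylhept-5-en-2-yl]-2-[(2S)-6-methyl-2-(3-methylbut-2-en-1-yl)-3,5-dioxoheptan-2-yl]-4,5-dihydrofuran-3-carboxylate F1; this places the furan oxygen on the correct carbon by construction and removes the silyl group. Dieckmann closure of the diketone carbon onto the ester of F1 (KOt-Bu, THF) would then give 16.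

2. Step 10. Facial selectivity at the new quaternary carbon may be poor, O-alkylation or attack at the substituted allyl terminus may compete, and the product may re-ionize under the catalyst. Fallback, setting out from 16 and rejoining at 17: acylation with allyl chloroformate and Et3N would give (2S,7S)-2-[(2S)-2-hydroxy-6-methylhept-5-en-2-yl]-7-methyl-7-(3-methylbut-2-en-1-yl)-5-(2-methylpropanoyl)-6-oxo-2,3,6,7-tetrahydro-1-benzofuran-4-yl prop-2-en-1-yl carbonate F2 (the site of O-acylation is inconsequential, since ionization returns the same enolate). Decarboxylative asymmetric allylation of F2 (Pd2(dba)3, (S)-t-Bu-PHOX, THF) within the tight ion pair would give (2S,5R,7S)-2-[(2S)-2-hydroxy-6-methylhept-5-en-2-yl]-7-methyl-7-(3-methylbut-2-en-1-yl)-5-(2-methylpropanoyl)-5-(prop-2-en-1-yl)-2,3-dihydro-1-benzofuran-4,6(5H,7H)-dione F3. Cross-metathesis of F3 with 2-methyl-2-butene (second-generation Grubbs catalyst, RuCl2(H2IMes)(PCy3)(=CHPh)) would convert the allyl group into prenyl and give 17.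

3. Step 3. Enantiofacial discrimination of the flat pyronate may be low, and the product may slowly racemize by re-ionization of its C–prenyl bond. Fallback, setting out from 4 and rejoining at 6: prenylation with prenyl acetate, Pd(PPh3)4 and Et3N would give rac-3-methyl-3-(3-methylbut-2-en-1-yl)-6-(propan-2-yl)-2H-pyran-2,4(3H)-dione F4, which is resolved by preparative supercritical-fluid chromatography on a chiral stationary phase to give 6.

Further compounds
F1 | step 8 | methyl (5S)-5-[(2S)-2-hydroxy-6-methylhept-5-en-2-yl]-2-[(2S)-6-methyl-2-(3-methylbut-2-en-1-yl)-3,5-dioxoheptan-2-yl]-4,5-dihydrofuran-3-carboxylate | CC(C)=CCC[C@](C)(O)[C@@H]1CC(C(=O)OC)=C(O1)[C@](C)(CC=C(C)C)C(=O)CC(=O)C(C)C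
F2 | step 10 | (2S,7S)-2-[(2S)-2-hydroxy-6-methylhept-5-en-2-yl]-7-methyl-7-(3-methylbut-2-en-1-yl)-5-(2-methylpropanoyl)-6-oxo-2,3,6,7-tetrahydro-1-benzofuran-4-yl prop-2-en-1-yl carbonate | CC(C)=CCC[C@](C)(O)[C@@H]1CC2=C(O1)[C@](C)(CC=C(C)C)C(=O)C(C(=O)C(C)C)=C2OC(=O)OCC=C
F3 | step 10 | (2S,5R,7S)-2-[(2S)-2-hydroxy-6-methylhept-5-en-2-yl]-7-methyl-7-(3-methylbut-2-en-1-yl)-5-(2-methylpropanoyl)-5-(prop-2-en-1-yl)-2,3-dihydro-1-benzofuran-4,6(5H,7H)-dione | CC(C)=CCC[C@](C)(O)[C@@H]1CC2=C(O1)[C@](C)(CC=C(C)C)C(=O)[C@](CC=C)(C(=O)C(C)C)C2=O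
F4 | step 3 | rac-3-methyl-3-(3-methylbut-2-en-1-yl)-6-(propan-2-yl)-2H-pyran-2,4(3H)-dione | CC(C)C1=CC(=O)C(C)(CC=C(C)C)C(=O)O1
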